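## Retrosynthetic overview

1. Target 12 ⇐ aryl bromide 9 + acrolein diethyl acetal 10 (Heck coupling, then acetal hydrolysis); 9 ⇐ trans ester 8 (ester reduction).
2. Key disconnection, C3–C3a of 8, leads back to (R)-flavanone 5. Iodine(III) turns the ketone α-carbon (C3 of 5) into an enolonium-type electrophile, and the ring-A carbon C4a shifts onto it from C4 (oxidative ring contraction). Two normally nucleophilic carbons (enol carbon, arene carbon) are joined, C4 becomes the ester carbon, and C2 relays its configuration to C3 (trans).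
3. 5 ⇐ chromone 3 + boronic acid 4 (catalytic asymmetric conjugate arylation; sets C2, the only catalyst-controlled stereocentre).
4. 3 ⇐ o-hydroxyacetophenone 1 + DMF dimethyl acetal.
5. Ring order: both benzene rings are bought; the pyranone ring is closed first (step 1) and contracted to the dihydrofuran ring in step 3.

Assumption: ketone 1 (5′-bromo-2′-hydroxy-3′-methoxyacetophenone) is taken as a purchasable catalogue building block.

## Route

Step 1
Reactants: 1 1-(5-bromo-2-hydroxy-3-methoxyphenyl)ethan-1-one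
Product: 3 6-bromo-8-methoxy-4H-chromen-4-one, via enaminone 2 (not isolated)
Conditions: Me2NCH(OMe)2 (2 equiv), PhMe, 100 °C; evaporate; AcOH, 100 °C
Reagents that add atoms: N,N-dimethylformamide dimethyl acetal, COC(OC)N(C)C
Why: Condensation of the methyl ketone with the amide acetal gives enaminone 2, and acid-promoted intramolecular O-addition with loss of Me2NH (enaminone chromone synthesis) closes the pyranone ring; no stereocentre is formed.

Step 2
Reactants: 3 6-bromo-8-methoxy-4H-chromen-4-one; 4 (3,4-dimethoxyphenyl)boronic acid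
Product: 5 (2R)-6-bromo-2-(3,4-dimethoxyphenyl)-8-methoxy-2,3-dihydro-4H-chromen-4-one
Conditions: Pd(OCOCF3)2 (5 mol%), (S)-t-BuPyOX (6 mol%), NH4PF6 (30 mol%), H2O (5 equiv), 4 (2 equiv), ClCH2CH2Cl, 60 °C
Reagents that add atoms: none
Why: Pd(II)/pyridine-oxazoline-catalysed asymmetric conjugate (1,4-) addition of the arylboronic acid to the chromone, in which the aryl–Pd species adds to C2 on the ligand-controlled face and the Pd enolate is protonated, sets C2 as R (the (S)-ligand is expected to give this sense by analogy with cyclic enones, the ligand antipode being the handle if it does not; Pd stays Pd(II), so the aryl bromide is untouched).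

Step 3
Reactants: 5 (2R)-6-bromo-2-(3,4-dimethoxyphenyl)-8-methoxy-2,3-dihydro-4H-chromen-4-one
Product: 8 methyl (2R,3R)-5-bromo-2-(3,4-dimethoxyphenyl)-7-methoxy-2,3-dihydro-1-benzofuran-3-carboxylate, via enol ether 6 (not isolated), via iodanyl ketal 7 (not isolated)
Conditions: PhI(OAc)2 (1.2 equiv), conc. H2SO4 (0.5 equiv), HC(OMe)3, 0 °C to rt; aq. NaHCO3
Reagents that add atoms: trimethyl orthoformate, COC(OC)OC; water, O
Why: Acid and orthoformate convert the ketone into enol ether 6, PhI(OAc)2 attacks C3 anti to the C2 aryl group to give the α-iodanyl ketal 7 (an enolonium equivalent), and the ring-A carbon C4a migrates from C4 to C3 with inversion and loss of PhI (iodine(III)-mediated oxidative 1,2-aryl shift, the known ring contraction of flavanones to methyl trans-2-aryl-2,3-dihydrobenzofuran-3-carboxylates), which forms the C3–C3a bond, places CO2Me trans to the aryl group (3R) and leaves C2 untouched.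

Step 4
Reactants: 8 methyl (2R,3R)-5-bromo-2-(3,4-dimethoxyphenyl)-7-methoxy-2,3-dihydro-1-benzofuran-3-carboxylate
Product: 9 [(2R,3S)-5-bromo-2-(3,4-dimethoxyphenyl)-7-methoxy-2,3-dihydro-1-benzofuran-3-yl]methanol
Conditions: LiAlH4 (1 equiv), THF, 0 °C; Rochelle salt work-up
Reagents that add atoms: none
Why: Hydride reduction of the ester to the primary alcohol at 0 °C leaves the aryl bromide, the benzylic ether and both stereocentres untouched (the C3 label changes from R to S only because CH2OH ranks below C2).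

Step 5
Reactants: 9 [(2R,3S)-5-bromo-2-(3,4-dimethoxyphenyl)-7-methoxy-2,3-dihydro-1-benzofuran-3-yl]methanol; 10 acrolein diethyl acetal
Product: 12 (E)-3-[(2R,3S)-2-(3,4-dimethoxyphenyl)-3-(hydroxymethyl)-7-methoxy-2,3-dihydro-1-benzofuran-5-yl]prop-2-enal (4-O-methylbalanophonin), via enal diethyl acetal 11 (not isolated)
Conditions: Pd(OAc)2 (3 mol%), n-Bu4NOAc (2 equiv), K2CO3 (1.5 equiv), KCl (1 equiv), 10 (3 equiv), DMF, 90 °C; then 2 M HCl, rt
Reagents that add atoms: water, O
Why: Mizoroki–Heck arylation of acrolein diethyl acetal under Jeffery/Cacchi conditions gives the E-configured enal acetal 11, which dilute acid hydrolyses to the E-enal; the free alcohol needs no protection and the ring stereocentres are not involved.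

## Compound list

1 | 1-(5-bromo-2-hydroxy-3-methoxyphenyl)ethan-1-one | CC(=O)c1cc(Br)cc(OC)c1O | starting material
2 | (E)-1-(5-bromo-2-hydroxy-3-methoxyphenyl)-3-(dimethylamino)prop-2-en-1-one | CN(C)/C=C/C(=O)c1cc(Br)cc(OC)c1O | intermediate
3 | 6-bromo-8-methoxy-4H-chromen-4-one | O=c1ccoc2c(OC)cc(Br)cc12 | intermediate
4 | (3,4-dimethoxyphenyl)boronic acid | COc1ccc(B(O)O)cc1OC | starting material
5 | (2R)-6-bromo-2-(3,4-dimethoxyphenyl)-8-methoxy-2,3-dihydro-4H-chromen-4-one | COc1ccc([C@H]2CC(=O)c3cc(Br)cc(OC)c3O2)cc1OC | intermediate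
6 | (2R)-6-bromo-2-(3,4-dimethoxyphenyl)-4,8-dimethoxy-2H-chromene | COC1=C[C@H](c2ccc(OC)c(OC)c2)Oc2c(OC)cc(Br)cc12 | intermediate
7 | (2S,3S)-3-[acetoxy(phenyl)-λ3-iodanyl]-6-bromo-2-(3,4-dimethoxyphenyl)-4,4,8-trimethoxychromane (iodanyl trans to aryl; C2 spatially as in 5, label changed by iodine priority) | COC1(OC)[C@@H](I(OC(C)=O)c2ccccc2)[C@H](c2ccc(OC)c(OC)c2)Oc2c(OC)cc(Br)cc12 | intermediate
8 | methyl (2R,3R)-5-bromo-2-(3,4-dimethoxyphenyl)-7-methoxy-2,3-dihydro-1-benzofuran-3-carboxylate (trans) | COc1ccc([C@@H]2Oc3c(OC)cc(Br)cc3[C@H]2C(=O)OC)cc1OC | intermediate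
9 | [(2R,3S)-5-bromo-2-(3,4-dimethoxyphenyl)-7-methoxy-2,3-dihydro-1-benzofuran-3-yl]methanol (trans) | COc1ccc([C@@H]2Oc3c(OC)cc(Br)cc3[C@H]2CO)cc1OC | intermediate
10 | acrolein diethyl acetal (3,3-diethoxyprop-1-ene) | C=CC(OCC)OCC | starting material
11 | {(2R,3S)-5-[(E)-3,3-diethoxyprop-1-en-1-yl]-2-(3,4-dimethoxyphenyl)-7-methoxy-2,3-dihydro-1-benzofuran-3-yl}methanol | COc1ccc([C@@H]2Oc3c(OC)cc(/C=C/C(OCC)OCC)cc3[C@H]2CO)cc1OC | intermediate
12 | (E)-3-[(2R,3S)-2-(3,4-dimethoxyphenyl)-3-(hydroxymethyl)-7-methoxy-2,3-dihydro-1-benzofuran-5-yl]prop-2-enal | COc1ccc([C@@H]2Oc3c(OC)cc(/C=C/C=O)cc3[C@H]2CO)cc1OC | target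

## Step count and risks

Total steps: 5. Longest linear sequence: 5 (1 → 3 → 5 → 8 → 9 → 12).

**Step 3 (ring contraction) is the most likely to fail.** The electron-rich 2-aryl group can migrate instead (isoflavone), elimination can give the flavone, and acid can open the pyranone ring and erode the ee. The fallback replaces the ring contraction by a Rh-carbenoid C–H insertion; it sets out from 1 and comes back to the route at 8. Ketone 1 is O-alkylated with 3,4-dimethoxybenzyl chloride (K2CO3, DMF, 60 °C) to give the aryl benzyl ether F1. The methyl ketone of F1 is converted by PhI(OH)OTs/HC(OMe)3 (oxidative aryl shift of an aryl methyl ketone) into the methyl arylacetate F2. Diazo transfer (p-ABSA, DBU, MeCN) gives the aryldiazoacetate F3. Rh2(S-PTTL)4 (or its enantiomer, whichever gives 2R) in toluene at −60 °C inserts the carbenoid into the benzylic C–H bond to give the cis-ester F4. NaOMe/MeOH then epimerises C3 to give 8.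

**Step 2 (asymmetric conjugate arylation) is second.** Chromones are sluggish acceptors, the electron-rich boronic acid can protodeboronate, and the ee or facial sense may fall short. The fallback forms the C2–O bond instead of the C2–aryl bond; it sets out from 1 and comes back at 5. Claisen–Schmidt condensation of 1 with 3,4-dimethoxybenzaldehyde (KOH, EtOH) gives the 2′-hydroxychalcone F5. A cinchona-derived bifunctional thiourea base cyclises it by enantioselective intramolecular oxa-Michael addition to 5, and one recrystallisation upgrades the ee.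

**Step 5 (Heck coupling) is third.** Oxidative addition to the electron-rich aryl bromide is slow, and β-hydride elimination towards the acetal carbon would give the saturated ester. The fallback uses formylation and olefination; it sets out from 9 and comes back at 12. Bromine–lithium exchange on 9 (n-BuLi, 2.2 equiv, THF, −78 °C) and a DMF quench give the aryl aldehyde F6. Wittig olefination with Ph3P=CHCHO (toluene, 80 °C) then gives the E-enal 12.

## Further compounds

F1 | step 3 | 1-{5-bromo-2-[(3,4-dimethoxybenzyl)oxy]-3-methoxyphenyl}ethan-1-one | CC(=O)c1cc(Br)cc(OC)c1OCc1ccc(OC)c(OC)c1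
F2 | step 3 | methyl 2-{5-bromo-2-[(3,4-dimethoxybenzyl)oxy]-3-methoxyphenyl}acetate | COC(=O)Cc1cc(Br)cc(OC)c1OCc1ccc(OC)c(OC)c1
F3 | step 3 | methyl 2-{5-bromo-2-[(3,4-dimethoxybenzyl)oxy]-3-methoxyphenyl}-2-diazoacetate | COC(=O)C(=[N+]=[N-])c1cc(Br)cc(OC)c1OCc1ccc(OC)c(OC)c1
F4 | step 3 | methyl (2R,3S)-5-bromo-2-(3,4-dimethoxyphenyl)-7-methoxy-2,3-dihydro-1-benzofuran-3-carboxylate (cis) | COc1ccc([C@@H]2Oc3c(OC)cc(Br)cc3[C@@H]2C(=O)OC)cc1OC
F5 | step 2 | (E)-1-(5-bromo-2-hydroxy-3-methoxyphenyl)-3-(3,4-dimethoxyphenyl)prop-2-en-1-one | COc1ccc(/C=C/C(=O)c2cc(Br)cc(OC)c2O)cc1OC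
F6 | step 5 | (2R,3S)-2-(3,4-dimethoxyphenyl)-3-(hydroxymethyl)-7-methoxy-2,3-dihydro-1-benzofuran-5-carbaldehyde | COc1ccc([C@@H]2Oc3c(OC)cc(C=O)cc3[C@H]2CO)cc1OC
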